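## Retrosynthetic overview

1. Set aside: the usual formaldehyde condensation of the two acylphloroglucinol monomers, which gives a statistical mixture of homo- and heterodimers.
2. Key disconnection: the bridge CH2–ring A bond, made last by a Knoevenagel/transfer-hydrogenation cascade between ring B aldehyde 6 and ring A carbon acid 8. The bridge carbon sits on ring B at the aldehyde oxidation level, so neither partner can homodimerise.
3. 6 ⇒ Rieche formylation of aspidinol 4 at its only free ring carbon; 4 ⇒ para-selective O-methylation of 3.
4. 3 and 8 ⇒ Friedel–Crafts acylation of 2-methylphloroglucinol 1 with butanoyl chloride 2 or pentanoyl chloride 7.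
5. Ring order: no ring is built. Both benzene rings come from 1; ring B is fully substituted first, ring A second, and they are joined in the final step.

Assumption: the target has no stereocentre and no stereogenic double bond, so "single enantiomer" is read as the achiral compound drawn; no stereocontrol is needed.

## Route

Step 1
Reactants: 1 2-methylbenzene-1,3,5-triol (2-methylphloroglucinol); 2 butanoyl chloride
Product: 3 1-(2,4,6-trihydroxy-3-methylphenyl)butan-1-one
Conditions: AlCl3 (3.5 equiv), PhNO2/CH2Cl2, 0 °C → 40 °C; ice/2 M aq. HCl work-up
Reagents that add atoms: none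
Why: Friedel–Crafts acylation: the two unsubstituted ring carbons of 1 are equivalent, so only one regioisomer can form, and the aluminium-chelated ketone deactivates the ring toward a second acylation; no stereocentre is created.

Step 2
Reactants: 3 1-(2,4,6-trihydroxy-3-methylphenyl)butan-1-one
Product: 4 1-(2,6-dihydroxy-4-methoxy-3-methylphenyl)butan-1-one (aspidinol)
Conditions: Me2SO4 (1.0 equiv), K2CO3 (1.05 equiv), acetone, 0 °C → rt
Reagents that add atoms: dimethyl sulfate, COS(=O)(=O)OC
Why: Williamson-type O-methylation under pKa control: the 4-OH, para to the ketone and not hydrogen-bonded to it, is the most acidic and most exposed hydroxyl, so one equivalent of base and of the hard methylating agent etherifies it while the two carbonyl-flanking hydroxyls stay chelated; no stereocentre is created.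

Step 3
Reactants: 4 1-(2,6-dihydroxy-4-methoxy-3-methylphenyl)butan-1-one (aspidinol)
Product: 6 3-butanoyl-2,4-dihydroxy-6-methoxy-5-methylbenzaldehyde, via alpha-chloro ether 5 (not isolated)
Conditions: Cl2CHOMe (1.5 equiv), TiCl4 (3.5 equiv), CH2Cl2, −20 → 0 °C; then 1 M aq. HCl, rt
Reagents that add atoms: dichloromethyl methyl ether, COC(Cl)Cl; water, O
Why: Rieche formylation: the titanium phenoxide directs the methoxychlorocarbenium electrophile to the only unsubstituted ring carbon (ortho to OH and OMe, para to OH), and the transient racemic alpha-chloro ether 5 is hydrolysed to the aldehyde on work-up, so no stereocentre remains.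

Step 4
Reactants: 1 2-methylbenzene-1,3,5-triol (2-methylphloroglucinol); 7 pentanoyl chloride
Product: 8 1-(2,4,6-trihydroxy-3-methylphenyl)pentan-1-one
Conditions: AlCl3 (3.5 equiv), PhNO2/CH2Cl2, 0 °C → 40 °C; ice/2 M aq. HCl work-up
Reagents that add atoms: none
Why: Friedel–Crafts acylation exactly as in step 1: symmetry of 1 allows a single regioisomer, the chelated ketone stops the reaction at monoacylation, and one ring C–H is left as the nucleophilic site for the coupling; no stereocentre is created.

Step 5
Reactants: 6 3-butanoyl-2,4-dihydroxy-6-methoxy-5-methylbenzaldehyde (1.0 equiv); 8 1-(2,4,6-trihydroxy-3-methylphenyl)pentan-1-one (1.1 equiv)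
Product: 10 1-[3-[(3-butanoyl-2,4-dihydroxy-6-methoxy-5-methylphenyl)methyl]-2,4,6-trihydroxy-5-methylphenyl]pentan-1-one, via quinone methide 9 (not isolated)
Conditions: diethyl 2,6-dimethyl-1,4-dihydropyridine-3,5-dicarboxylate (Hantzsch ester, 1.3 equiv), L-proline (20 mol%), (PhO)2P(O)OH (10 mol%), EtOH/CH2Cl2 1:1, 40 °C, Ar, dark
Reagents that add atoms: none
Why: Proposed new method: a three-component reductive alkylation (amine-catalysed Knoevenagel condensation followed by transfer hydrogenation) carried over from cyclic 1,3-diones to an acylphloroglucinol: the proline iminium of 6 is attacked by the only free ring carbon of 8 (Betti-type aza-Friedel–Crafts step), loss of proline gives quinone methide 9, and acid-activated 9 accepts hydride at its exocyclic carbon from the Hantzsch ester, which rearomatises ring A and touches neither the aldehyde nor the chelated aryl ketones; the closest known reactions are the proline/Hantzsch ester reductive alkylation of 1,3-diones with aldehydes and the Brønsted acid-catalysed Hantzsch ester reduction of ortho-quinone methides, and because both rings are fully substituted after coupling and no free one-carbon unit is present, homodimers cannot form and no stereocentre is created.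

## Compound list

1 | 2-methylbenzene-1,3,5-triol (2-methylphloroglucinol) | Cc1c(O)cc(O)cc1O | starting material
2 | butanoyl chloride | CCCC(=O)Cl | starting material
3 | 1-(2,4,6-trihydroxy-3-methylphenyl)butan-1-one | CCCC(=O)c1c(O)c(C)c(O)cc1O | intermediate
4 | 1-(2,6-dihydroxy-4-methoxy-3-methylphenyl)butan-1-one (aspidinol) | CCCC(=O)c1c(O)c(C)c(OC)cc1O | intermediate
5 | 1-[3-[chloro(methoxy)methyl]-2,6-dihydroxy-4-methoxy-5-methylphenyl]butan-1-one (racemic, titanium-bound alpha-chloro ether) | CCCC(=O)c1c(O)c(C)c(OC)c(C(Cl)OC)c1O | intermediate
6 | 3-butanoyl-2,4-dihydroxy-6-methoxy-5-methylbenzaldehyde | CCCC(=O)c1c(O)c(C)c(OC)c(C=O)c1O | intermediate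
7 | pentanoyl chloride | CCCCC(=O)Cl | starting material
8 | 1-(2,4,6-trihydroxy-3-methylphenyl)pentan-1-one | CCCCC(=O)c1c(O)c(C)c(O)cc1O | intermediate
9 | 6-[(3-butanoyl-2,4-dihydroxy-6-methoxy-5-methylphenyl)methylidene]-3,5-dihydroxy-2-methyl-4-pentanoylcyclohexa-2,4-dien-1-one (quinone methide; one tautomer drawn, alkene geometry not defined) | CCCCC(=O)C1=C(O)C(=Cc2c(O)c(C(=O)CCC)c(O)c(C)c2OC)C(=O)C(C)=C1O | intermediate
10 | 1-[3-[(3-butanoyl-2,4-dihydroxy-6-methoxy-5-methylphenyl)methyl]-2,4,6-trihydroxy-5-methylphenyl]pentan-1-one (CNP0210501.0, achiral) | CCCCC(=O)c1c(O)c(C)c(O)c(Cc2c(O)c(C(=O)CCC)c(O)c(C)c2OC)c1O | target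

## Step count and risk

Total steps: 5. Longest linear sequence: 4 steps (1 → 3 → 4 → 6 → 10); step 4 is the convergent branch.

The three steps most likely to fail are steps 5, 2 and 3.

Step 5 is the key coupling and the riskiest step. The aldehyde of 6 is a hindered, push–pull deactivated vinylogous acid and may condense slowly. Quinone methide 9 is strongly stabilised and may resist hydride transfer. Reduction by way of the ring B quinone methide could give some 5-methylaspidinol, and a second molecule of 8 could add to 9. The fallback sets out from 6 and comes back at 10 without any reductant in the bond-forming event. Compound 6 is reductively aminated (Me2NH, NaBH(OAc)3, AcOH, 1,2-dichloroethane, rt) to the Mannich base 1-[3-[(dimethylamino)methyl]-2,6-dihydroxy-4-methoxy-5-methylphenyl]butan-1-one F1. Heating F1 with 8 in dioxane at 100 °C expels dimethylamine to give the ortho-quinone methide of ring B, which is trapped by the free ring carbon of 8 to give 10.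

Step 2 may give the 6-O-methyl isomer, the dimethyl ether or some ring C-methylation alongside 4. The fallback sets out from 3 and comes back at 4, replacing kinetic selectivity by chelation control. Compound 3 is exhaustively methylated (Me2SO4 in excess, K2CO3, acetone, reflux) to 1-(2,4,6-trimethoxy-3-methylphenyl)butan-1-one F2. BCl3 (3 equiv, CH2Cl2, −78 °C → rt) then cleaves only the two methyl ethers that can chelate boron to the ketone oxygen; the para-methoxy group cannot chelate and survives, giving 4.

Step 3 may suffer from low conversion, because the ring is deactivated by the acyl group and by titanium chelation, or from O-formylation or partial loss of the methyl ether. The fallback sets out from 4 and comes back at 10, bypassing aldehyde 6 altogether. A boronate-templated ortho-hydroxymethylation of 4 (PhB(OH)2, paraformaldehyde, cat. EtCO2H, toluene, reflux, Dean–Stark) delivers the one-carbon unit only ortho to the 6-OH and gives 1-(7-hydroxy-5-methoxy-6-methyl-2-phenyl-4H-1,3,2-benzodioxaborin-8-yl)butan-1-one F3. Heating F3 with 8 (cat. TsOH, dioxane, 80 °C) opens the dioxaborin to the ring B ortho-quinone methide, which 8 captures to give 10.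

Further compounds
F1 | step 5 | 1-[3-[(dimethylamino)methyl]-2,6-dihydroxy-4-methoxy-5-methylphenyl]butan-1-one | CCCC(=O)c1c(O)c(C)c(OC)c(CN(C)C)c1O
F2 | step 2 | 1-(2,4,6-trimethoxy-3-methylphenyl)butan-1-one | CCCC(=O)c1c(OC)c(C)c(OC)cc1OC
F3 | step 3 | 1-(7-hydroxy-5-methoxy-6-methyl-2-phenyl-4H-1,3,2-benzodioxaborin-8-yl)butan-1-one | CCCC(=O)c1c(O)c(C)c(OC)c2COB(c3ccccc3)Oc12
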